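**Strategy.** Ring B (C1' OH, C2' OAr, C4' and C6' Br) is built, not coupled. Its C2'(OAr)–C1'(OH)–C6' edge is read as a 4-aryloxyacetoacetate and C3'–C4'–C5' as malonaldehyde, so the hindered diaryl ether oxygen is attached beforehand by SN2 alkylation of 2,4-dibromo-6-methoxyphenol at a CH2 group. One Lewis-acid (3+3) cyclocondensation of the bis(silyl enol ether) 8, 4-(2,4-dibromo-6-methoxyphenoxy)-1-methoxy-1,3-bis(trimethylsilyloxy)buta-1,3-diene, with 1,1,3,3-tetramethoxypropane forms C2'–C3' and C5'–C6' and closes ring B as a 3-aryloxysalicylate. The ester left on C6', ortho to the C1' hydroxyl, is later replaced by bromine with loss of CO2, while C4' is brominated para to OH.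

Key step: step 5

Remark on the chemistry: 4-bromo-2-methoxyphenol is taken as the entry to ring A because the second bromine must go ortho to OH (C6). Without amine direction, bromination of a guaiacol can instead attack C5, para to OMe. The C=C geometry of 6 and 8 is left undefined, since all isomers converge on the same arene.

**Step 1**
Reactants: 1 4-bromo-2-methoxyphenol
Product: 2 2,4-dibromo-6-methoxyphenol
Conditions: NBS (1.05 equiv), iPr2NH (0.1 equiv), CH2Cl2, 0 → 20 °C
Reagents that add atoms: N-bromosuccinimide, O=C1CCC(=O)N1Br
Why: Amine-catalysed electrophilic aromatic bromination, in which an N-bromoamine hydrogen-bonded to the phenol delivers bromine to C6, the only free position ortho to OH, and not to C5 para to OMe.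

**Step 2**
Reactants: 2 2,4-dibromo-6-methoxyphenol; 3 methyl 4-chloroacetoacetate (methyl 4-chloro-3-oxobutanoate)
Product: 5 methyl 4-(2,4-dibromo-6-methoxyphenoxy)-3-oxobutanoate, via sodium phenolate 4 (not isolated)
Conditions: NaH (2.1 equiv), THF/DMF, 0 °C; then 3, NaI (0.1 equiv), 0 → 60 °C; then 1 M HCl
Reagents that add atoms: none
Why: Williamson ether synthesis, in which the phenolate displaces chloride by SN2 at the primary CH2 next to the ketone while the second equivalent of NaH holds the 1,3-dicarbonyl unit as its enolate and so limits self-condensation.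

**Step 3**
Reactants: 5 methyl 4-(2,4-dibromo-6-methoxyphenoxy)-3-oxobutanoate
Product: 6 methyl 4-(2,4-dibromo-6-methoxyphenoxy)-3-(trimethylsilyloxy)but-2-enoate (E/Z mixture)
Conditions: Me3SiCl (1.5 equiv), Et3N (1.6 equiv), toluene, 20 °C
Reagents that add atoms: chlorotrimethylsilane, C[Si](C)(C)Cl
Why: Silyl enol ether formation by O-silylation of the enolised beta-ketoester; the C2 hydrogens between the two carbonyls are the most acidic, so the ester-conjugated 3-silyloxy enoate should form.

**Step 4**
Reactants: 6 methyl 4-(2,4-dibromo-6-methoxyphenoxy)-3-(trimethylsilyloxy)but-2-enoate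
Product: 8 4-(2,4-dibromo-6-methoxyphenoxy)-1-methoxy-1,3-bis(trimethylsilyloxy)buta-1,3-diene (geometry undefined), via lithium dienolate 7 (not isolated)
Conditions: LiN(iPr)2 (LDA, 1.1 equiv), THF, −78 °C, 30 min; then Me3SiCl (1.3 equiv), −78 → 20 °C; used crude
Reagents that add atoms: chlorotrimethylsilane, C[Si](C)(C)Cl
Why: Kinetic gamma-deprotonation of the vinylogous ester to the extended enolate and O-silylation gives the silyl ketene acetal; near-stoichiometric base and short contact at −78 °C are meant to spare the ring A C–H flanked by two bromines.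

**Step 5**
Reactants: 8 4-(2,4-dibromo-6-methoxyphenoxy)-1-methoxy-1,3-bis(trimethylsilyloxy)buta-1,3-diene; 9 1,1,3,3-tetramethoxypropane
Product: 12 methyl 3-(2,4-dibromo-6-methoxyphenoxy)-2-hydroxybenzoate, via open-chain silyl enol ether 10 (not isolated), via dimethoxycyclohexanone ester 11 (not isolated)
Conditions: Me3SiOTf (0.3 equiv), CH2Cl2, −78 → 20 °C; then 10% aq. HCl
Reagents that add atoms: none
Why: Me3SiOTf ionises one acetal of 9 to a methoxycarbenium ion, which the terminal, aryloxy-bearing carbon of 8 (future C2') attacks in a vinylogous Mukaiyama aldol-type addition, forming C2'–C3' in 10 and regenerating the silyl Lewis acid. Ionisation of the second acetal lets the ester-bearing enol carbon (future C6') close ring B by an intramolecular Mukaiyama aldol reaction, a 6-(enolendo)-exo-trig closure onto the oxocarbenium carbon that forms C5'–C6' and gives 11, which loses two MeOH under acid and enolises to the arene. The closest known reaction type is the Lewis-acid (3+3) cyclocondensation of 1,3-bis(silyloxy)-1,3-dienes with malonaldehyde bis-acetals or 3-silyloxyenones to salicylates, which is known to accept 4-aryloxy dienes. No stereocentre survives, because the sp3 centres of 10 and 11 are erased on aromatisation, so their configuration and the diene geometry do not matter. The step needs carbon–carbon bond formation at both diene termini: silyl enol ethers react at carbon under these conditions, the symmetric three-carbon dielectrophile makes both orientations identical, and the blocked ortho positions of ring A (Br, OMe) rule out acid-induced benzofuran formation from the aryloxy ketone.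

**Step 6**
Reactants: 12 methyl 3-(2,4-dibromo-6-methoxyphenoxy)-2-hydroxybenzoate
Product: 14 3-(2,4-dibromo-6-methoxyphenoxy)-2-hydroxybenzoic acid, via disodium salt 13 (not isolated)
Conditions: NaOH (4 equiv), MeOH/H2O, reflux; then aq. HCl
Reagents that add atoms: sodium hydroxide, [Na+].[OH-]
Why: Ester saponification (acyl–oxygen hydrolysis by hydroxide); the unactivated diaryl ether, aryl methyl ether and aryl bromides are inert to aqueous hydroxide.

**Step 7**
Reactants: 14 3-(2,4-dibromo-6-methoxyphenoxy)-2-hydroxybenzoic acid
Product: 16 2,4-dibromo-6-(2,4-dibromo-6-methoxyphenoxy)phenol, via 5-bromo acid 15 (not isolated)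
Conditions: Br2 (2.1 equiv), NaOAc (3 equiv), AcOH/H2O, 20 °C; then aq. NaHSO3
Reagents that add atoms: bromine, BrBr
Why: Electrophilic aromatic bromination para to the phenol OH (C4') is followed by ipso attack at C6' and loss of CO2 from the resulting beta-keto-acid-type dienone (bromodecarboxylation of a salicylic acid); the doubly brominated anisole-type ring A is far less reactive than the phenol ring, so two equivalents of Br2 should stop at the tetrabromide.

**Compound list**
1 | 4-bromo-2-methoxyphenol | COc1cc(Br)ccc1O | starting material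
2 | 2,4-dibromo-6-methoxyphenol | COc1cc(Br)cc(Br)c1O | intermediate
3 | methyl 4-chloroacetoacetate | COC(=O)CC(=O)CCl | starting material
4 | sodium 2,4-dibromo-6-methoxyphenolate (not isolated) | [Na+].COc1cc(Br)cc(Br)c1[O-] | intermediate
5 | methyl 4-(2,4-dibromo-6-methoxyphenoxy)-3-oxobutanoate | COC(=O)CC(=O)COc1c(Br)cc(Br)cc1OC | intermediate
6 | methyl 4-(2,4-dibromo-6-methoxyphenoxy)-3-(trimethylsilyloxy)but-2-enoate, E/Z mixture | COC(=O)C=C(O[Si](C)(C)C)COc1c(Br)cc(Br)cc1OC | intermediate
7 | lithium dienolate of 6, deprotonated at C4 (not isolated) | [Li+].COC([O-])=CC(O[Si](C)(C)C)=COc1c(Br)cc(Br)cc1OC | intermediate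
8 | 4-(2,4-dibromo-6-methoxyphenoxy)-1-methoxy-1,3-bis(trimethylsilyloxy)buta-1,3-diene, double-bond geometry undefined | COC(O[Si](C)(C)C)=CC(O[Si](C)(C)C)=COc1c(Br)cc(Br)cc1OC | intermediate
9 | 1,1,3,3-tetramethoxypropane | COC(CC(OC)OC)OC | starting material
10 | methyl 4-(2,4-dibromo-6-methoxyphenoxy)-5,7,7-trimethoxy-3-(trimethylsilyloxy)hept-2-enoate, stereoisomer mixture (not isolated) | COC(=O)C=C(O[Si](C)(C)C)C(Oc1c(Br)cc(Br)cc1OC)C(OC)CC(OC)OC | intermediate
11 | methyl 3-(2,4-dibromo-6-methoxyphenoxy)-4,6-dimethoxy-2-oxocyclohexane-1-carboxylate, stereoisomer mixture (not isolated) | COC(=O)C1C(OC)CC(OC)C(Oc2c(Br)cc(Br)cc2OC)C1=O | intermediate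
12 | methyl 3-(2,4-dibromo-6-methoxyphenoxy)-2-hydroxybenzoate | COC(=O)c1cccc(Oc2c(Br)cc(Br)cc2OC)c1O | intermediate
13 | disodium 3-(2,4-dibromo-6-methoxyphenoxy)-2-oxidobenzoate (not isolated) | [Na+].[Na+].[O-]C(=O)c1cccc(Oc2c(Br)cc(Br)cc2OC)c1[O-] | intermediate
14 | 3-(2,4-dibromo-6-methoxyphenoxy)-2-hydroxybenzoic acid | OC(=O)c1cccc(Oc2c(Br)cc(Br)cc2OC)c1O | intermediate
15 | 5-bromo-3-(2,4-dibromo-6-methoxyphenoxy)-2-hydroxybenzoic acid (not isolated) | OC(=O)c1cc(Br)cc(Oc2c(Br)cc(Br)cc2OC)c1O | intermediate
16 | 2,4-dibromo-6-(2,4-dibromo-6-methoxyphenoxy)phenol | COc1cc(Br)cc(Br)c1Oc1cc(Br)cc(Br)c1O | target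

**Totals.** Total step count: 7. Longest linear sequence: 7 steps (1 → 16).

**Steps most likely to fail**

Step 5. The moisture-sensitive diene may lose its silyl groups before carbon–carbon bond formation, or the sequence may stall after the first addition so that ring closure and aromatisation stay incomplete. The fallback takes ring B from a preformed arene and sets out from phenol 2. SNAr with 2-fluorobenzaldehyde (K2CO3, DMAc, 140 °C) should give 2-(2,4-dibromo-6-methoxyphenoxy)benzaldehyde F1. Baeyer–Villiger (Dakin-type) oxidation with mCPBA in CH2Cl2 should give 2-(2,4-dibromo-6-methoxyphenoxy)phenyl formate F2. KOH in aqueous MeOH should cleave it to 2-(2,4-dibromo-6-methoxyphenoxy)phenol F3. Br2 (2 equiv, NaOAc, AcOH) then brominates ortho and para to the free OH, and the route is rejoined at target 16.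

Step 4. The amide base may also deprotonate ring A at the C–H between the two bromines, leading to aryl silylation or bromine migration, or the dienolate may be silylated on carbon instead of oxygen. The fallback avoids any strong base and sets out from ketoester 5. Soft enolisation with Me3SiOTf (2.2 equiv) and Et3N (2.5 equiv) in Et2O at 0 °C should silylate both carbonyl oxygens in one operation, bypassing 6 and 7 and coming back to the route at diene 8; no new compound is made.

Step 2. Displacement by the hindered, weakly nucleophilic phenolate may be slow, so that the chloroketoester self-condenses or cyclises first. The fallback builds the ketoester from the other end and sets out from phenol 2. Alkylation with chloroacetic acid (aq. NaOH, reflux) should give (2,4-dibromo-6-methoxyphenoxy)acetic acid F4. Activation with 1,1'-carbonyldiimidazole in THF should give 1-[(2,4-dibromo-6-methoxyphenoxy)acetyl]imidazole F5. Claisen-type acylation of potassium methyl malonate (KO2CCH2CO2Me, MgCl2, Et3N) should give the acylmalonic half ester 2-[(2,4-dibromo-6-methoxyphenoxy)acetyl]-3-methoxy-3-oxopropanoic acid F6, which decarboxylates on acidic work-up and returns to the route at ketoester 5.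

**Further compounds**
F1 | step 5 | 2-(2,4-dibromo-6-methoxyphenoxy)benzaldehyde | O=Cc1ccccc1Oc1c(Br)cc(Br)cc1OC
F2 | step 5 | 2-(2,4-dibromo-6-methoxyphenoxy)phenyl formate | O=COc1ccccc1Oc1c(Br)cc(Br)cc1OC
F3 | step 5 | 2-(2,4-dibromo-6-methoxyphenoxy)phenol | Oc1ccccc1Oc1c(Br)cc(Br)cc1OC
F0 | step 4 | none | none
F4 | step 2 | (2,4-dibromo-6-methoxyphenoxy)acetic acid | OC(=O)COc1c(Br)cc(Br)cc1OC
F5 | step 2 | 1-[(2,4-dibromo-6-methoxyphenoxy)acetyl]imidazole | O=C(COc1c(Br)cc(Br)cc1OC)n1ccnc1
F6 | step 2 | 2-[(2,4-dibromo-6-methoxyphenoxy)acetyl]-3-methoxy-3-oxopropanoic acid | COC(=O)C(C(=O)O)C(=O)COc1c(Br)cc(Br)cc1OC
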